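**Strategy.** The molecule consists of two identical ring A–O–ring B(–ring F) arms, ether-linked through B4 to ring C, which also carries the chlorinated ring G. The plan rests on building the pentasubstituted ring B (oxygens at B1, B3, B4 and B5, aryl ring F at B6, hydrogen at B2) from a squarate-derived cyclobutenone. A single thermolysis turns a 2-aryl-3-methoxy-4-alkoxy-4-(1-methoxyvinyl)cyclobutenone into the B–F biaryl phenol: it forms the B1–B2 bond, closes ring B and leaves the para oxygens differentiated, B1 free and B4 protected. The precursor comes from two successive organolithium additions to dimethyl squarate, so the crowded B6–F bond originates from an ordinary aryllithium addition to a carbonyl group.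

Key step: step 3

Remarks on the chemistry (assumptions):
- Ring letters: A = 2,4,6-trioxygenated phenoxy ring on B1; F = 2,4,6-trioxygenated phenyl ring on B6; C = central ring; G = 4-chloro-3,5-dihydroxyphenoxy ring. The second arm (rings D, E, H) is identical to B, A, F, so one arm phenol is made and used twice.
- The B4 oxygen is capped as a methoxymethyl (MOM) acetal, not as a silyl ether. An aryl silyl ether would be cleaved or passed between phenoxides in the hot basic copper etherification that follows the key step; the acetal is inert there and comes off with dilute acid.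
- The target has no stereocentre. Compounds 4, 5, 9 and 10 are racemic, and their single stereocentre disappears in step 3.
- Commercial starting materials: 1, 2, 7, 14, 17 and 22.

**Step 1**
Reactants: 1 dimethyl squarate; 2 1,3,5-trimethoxybenzene
Product: 6 3-methoxy-4-(2,4,6-trimethoxyphenyl)cyclobut-3-ene-1,2-dione, via 2,4,6-trimethoxyphenyllithium 3 (not isolated), via lithium cyclobutenolate 4 (not isolated), via trifluoroacetate ester 5 (not isolated)
Conditions: 2, n-BuLi, THF, 0 °C → rt; add to 1, THF, −78 °C; TFAA, −78 °C; aq. NH4Cl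
Reagents that add atoms: water, O
Why: Directed ortho-lithiation between two methoxy groups, 1,2-addition of the aryllithium to one squarate carbonyl and trifluoroacetylation–hydrolysis of the adduct (the standard squarate addition/rearrangement to a 3-aryl-4-alkoxycyclobutenedione, with loss of methanol) should create the hindered B6–F bond as a simple carbonyl addition.

**Step 2**
Reactants: 6 3-methoxy-4-(2,4,6-trimethoxyphenyl)cyclobut-3-ene-1,2-dione; 7 methyl vinyl ether
Product: 10 racemic 3-methoxy-4-(methoxymethoxy)-4-(1-methoxyvinyl)-2-(2,4,6-trimethoxyphenyl)cyclobut-2-en-1-one, via 1-methoxyvinyllithium 8 (not isolated), via lithium alkoxide adduct 9 (not isolated)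
Conditions: 7, t-BuLi, THF, −78 → 0 °C; 6, THF, −78 °C; MOMCl, −78 → 0 °C; aq. NaHCO3
Reagents that add atoms: chloromethyl methyl ether (MOMCl), COCCl
Why: 1,2-Addition of the α-alkoxyvinyllithium should take place at the carbonyl next to the methoxy-bearing carbon, because the other carbonyl is deactivated as a vinylogous ester, and the tertiary lithium alkoxide is then O-alkylated by the reactive chloromethyl ether (Williamson-type acetal formation), the new stereocentre being formed without control as a racemate.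

**Step 3**
Reactants: 10 racemic 3-methoxy-4-(methoxymethoxy)-4-(1-methoxyvinyl)-2-(2,4,6-trimethoxyphenyl)cyclobut-2-en-1-one
Product: 13 3,5-dimethoxy-4-(methoxymethoxy)-2-(2,4,6-trimethoxyphenyl)phenol, via dienylketene 11 (not isolated), via cyclohexadienone 12 (not isolated)
Conditions: toluene (dilute, degassed), 110 °C, argon
Reagents that add atoms: none
Why: Heating should trigger a thermal conrotatory 4π electrocyclic opening of the cyclobutenone bond between the carbonyl carbon and the acetal-bearing carbon, in which the methoxymethoxy donor rotates outward (torquoselectivity) so that the 1-methoxyvinyl group ends up cis to the ketene-bearing carbon in (Z)-dienylketene 11. A disrotatory 6π electrocyclisation then joins the ketene carbon (B1) to the vinyl terminus (B2), closing the six-membered ring B as dienone 12, and enolisation aromatises it to phenol 13. This is a Moore rearrangement, the closest known reaction type being the conversion of squarate-derived 4-alkenyl-4-oxycyclobutenones into mono-protected hydroquinones. No stereocentre is created and the one in 10 is erased. The step needs outward rotation of the oxygen substituent and a single regiochemistry: the first is secured by the donor character of the acetal oxygen, the second is already written into the order of the two carbonyl additions, the cap on the C4 oxygen blocks lactonisation of the ketene, and the aryl group on C2 cannot act as a 6π partner.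

**Step 4**
Reactants: 13 3,5-dimethoxy-4-(methoxymethoxy)-2-(2,4,6-trimethoxyphenyl)phenol; 14 2-iodo-1,3,5-trimethoxybenzene
Product: 15 1,3-dimethoxy-2-(methoxymethoxy)-5-(2,4,6-trimethoxyphenoxy)-4-(2,4,6-trimethoxyphenyl)benzene
Conditions: CuI (cat.), picolinic acid, K3PO4, DMSO, 100 °C, argon
Reagents that add atoms: none
Why: Ullmann-type copper-catalysed O-arylation with a picolinate ligand is established for ortho-substituted phenols and ortho-substituted aryl iodides, and the MOM acetal and the methyl ethers are inert to the phosphate base.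

**Step 5**
Reactants: 15 1,3-dimethoxy-2-(methoxymethoxy)-5-(2,4,6-trimethoxyphenoxy)-4-(2,4,6-trimethoxyphenyl)benzene
Product: 16 2,6-dimethoxy-4-(2,4,6-trimethoxyphenoxy)-3-(2,4,6-trimethoxyphenyl)phenol (arm phenol)
Conditions: HCl (aq., cat.), MeOH/THF, 50 °C
Reagents that add atoms: none
Why: Acid-catalysed acetal methanolysis (MOM cleavage) should free only the B4 phenol, since aryl methyl ethers and diaryl ethers are stable to dilute acid.

**Step 6**
Reactants: 16 arm phenol (two equivalents); 17 2,6-difluoro-4-methoxybenzaldehyde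
Product: 19 2,6-bis[2,6-dimethoxy-4-(2,4,6-trimethoxyphenoxy)-3-(2,4,6-trimethoxyphenyl)phenoxy]-4-methoxybenzaldehyde, via monoaryl ether fluoroaldehyde 18 (not isolated)
Conditions: 16 (2.2 equiv), Cs2CO3, DMSO, 110 °C, argon
Reagents that add atoms: none
Why: Two consecutive nucleophilic aromatic substitutions (addition–elimination) by the caesium phenoxide should displace both fluorides, each activated by the ortho formyl group, while the 4-methoxy group lies meta to both and takes up no charge of the Meisenheimer adducts.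

**Step 7**
Reactants: 19 2,6-bis(aryloxy)-4-methoxybenzaldehyde
Product: 21 2,6-bis[2,6-dimethoxy-4-(2,4,6-trimethoxyphenoxy)-3-(2,4,6-trimethoxyphenyl)phenoxy]-4-methoxyphenol, via aryl formate 20 (not isolated)
Conditions: mCPBA (1.2 equiv), CH2Cl2, 0 °C → rt; then K2CO3 (cat.), MeOH, rt
Reagents that add atoms: meta-chloroperoxybenzoic acid (mCPBA), OOC(=O)c1cccc(Cl)c1
Why: In this Dakin-type Baeyer–Villiger oxidation the electron-rich, doubly ortho-oxygenated aryl group migrates in preference to hydride, giving the formate, which mild methanolysis converts into the phenol that becomes the ring C–O–ring G oxygen.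

**Step 8**
Reactants: 22 2-chloro-1,3-dimethoxybenzene
Product: 24 2-chloro-5-iodo-1,3-dimethoxybenzene, via arylboronic pinacol ester 23 (not isolated)
Conditions: B2pin2 (0.55 equiv), [Ir(OMe)(cod)]2 (cat.), dtbpy, THF, 80 °C; then CuI (cat.), 1,10-phenanthroline, KI, MeOH/H2O, air, 80 °C
Reagents that add atoms: potassium iodide, [K+].[I-]; bis(pinacolato)diboron, CC1(C)OB(OC1(C)C)B1OC(C)(C)C(C)(C)O1 (supplies the boryl group of 23 only)
Why: Sterically controlled iridium-catalysed C–H borylation should select C5, the only C–H flanked by two hydrogens, and copper-mediated aerobic iododeboronation of the boronate in the same pot gives the iodide.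

**Step 9**
Reactants: 21 2,6-bis(aryloxy)-4-methoxyphenol; 24 2-chloro-5-iodo-1,3-dimethoxybenzene
Product: 25 2-(4-chloro-3,5-dimethoxyphenoxy)-5-methoxy-1,3-bis[2,6-dimethoxy-4-(2,4,6-trimethoxyphenoxy)-3-(2,4,6-trimethoxyphenyl)phenoxy]benzene (nonadecamethyl ether of the target)
Conditions: CuI (cat.), picolinic acid, K3PO4, DMSO, 100 °C, argon
Reagents that add atoms: none
Why: Ullmann-type copper-catalysed O-arylation should engage the unhindered C–I bond and leave the C–Cl bond, which is shielded by two methoxy groups and far less reactive toward copper, untouched.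

**Step 10**
Reactants: 25 nonadecamethyl ether of the target
Product: 26 CNP0275555.0, 4-(4-chloro-3,5-dihydroxyphenoxy)-3,5-bis[2,6-dihydroxy-4-(2,4,6-trihydroxyphenoxy)-3-(2,4,6-trihydroxyphenyl)phenoxy]phenol
Conditions: BBr3 (large excess), CH2Cl2, −78 °C → rt, argon; MeOH, then H2O
Reagents that add atoms: none
Why: Lewis-acid-mediated cleavage of aryl methyl ethers (BBr3 demethylation, bromide attack on the methyl group of the boron-complexed ether) should remove all nineteen methyl groups, while the diaryl ether bonds and the aryl chloride do not react.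

**Compound list**

1 | dimethyl squarate (3,4-dimethoxycyclobut-3-ene-1,2-dione) | COC1=C(OC)C(=O)C1=O | starting material
2 | 1,3,5-trimethoxybenzene | COc1cc(OC)cc(OC)c1 | starting material
3 | 2,4,6-trimethoxyphenyllithium | [Li]c1c(OC)cc(OC)cc1OC | intermediate (not isolated)
4 | racemic lithium 2,3-dimethoxy-4-oxo-1-(2,4,6-trimethoxyphenyl)cyclobut-2-en-1-olate | [Li+].[O-]C1(c2c(OC)cc(OC)cc2OC)C(OC)=C(OC)C1=O | intermediate (not isolated)
5 | racemic 2,3-dimethoxy-4-oxo-1-(2,4,6-trimethoxyphenyl)cyclobut-2-en-1-yl trifluoroacetate | O=C(OC1(c2c(OC)cc(OC)cc2OC)C(OC)=C(OC)C1=O)C(F)(F)F | intermediate (not isolated)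
6 | 3-methoxy-4-(2,4,6-trimethoxyphenyl)cyclobut-3-ene-1,2-dione | COC1=C(c2c(OC)cc(OC)cc2OC)C(=O)C1=O | intermediate
7 | methyl vinyl ether | COC=C | starting material
8 | 1-methoxyvinyllithium | [Li]C(=C)OC | intermediate (not isolated)
9 | racemic lithium 2-methoxy-1-(1-methoxyvinyl)-4-oxo-3-(2,4,6-trimethoxyphenyl)cyclobut-2-en-1-olate | [Li+].[O-]C1(C(=C)OC)C(OC)=C(c2c(OC)cc(OC)cc2OC)C1=O | intermediate (not isolated)
10 | racemic 3-methoxy-4-(methoxymethoxy)-4-(1-methoxyvinyl)-2-(2,4,6-trimethoxyphenyl)cyclobut-2-en-1-one | O=C1C(c2c(OC)cc(OC)cc2OC)=C(OC)C1(OCOC)C(OC)=C | intermediate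
11 | (3Z)-3,5-dimethoxy-4-(methoxymethoxy)-2-(2,4,6-trimethoxyphenyl)hexa-1,3,5-trien-1-one (dienylketene) | O=C=C(c1c(OC)cc(OC)cc1OC)/C(OC)=C(OCOC)\C(OC)=C | intermediate (not isolated)
12 | 3,5-dimethoxy-4-(methoxymethoxy)-2-(2,4,6-trimethoxyphenyl)cyclohexa-2,4-dien-1-one | O=C1CC(OC)=C(OCOC)C(OC)=C1c1c(OC)cc(OC)cc1OC | intermediate (not isolated)
13 | 3,5-dimethoxy-4-(methoxymethoxy)-2-(2,4,6-trimethoxyphenyl)phenol | COCOc1c(OC)cc(O)c(-c2c(OC)cc(OC)cc2OC)c1OC | intermediate
14 | 2-iodo-1,3,5-trimethoxybenzene | COc1cc(OC)c(I)c(OC)c1 | starting material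
15 | 1,3-dimethoxy-2-(methoxymethoxy)-5-(2,4,6-trimethoxyphenoxy)-4-(2,4,6-trimethoxyphenyl)benzene | COCOc1c(OC)cc(Oc2c(OC)cc(OC)cc2OC)c(-c2c(OC)cc(OC)cc2OC)c1OC | intermediate
16 | 2,6-dimethoxy-4-(2,4,6-trimethoxyphenoxy)-3-(2,4,6-trimethoxyphenyl)phenol (arm phenol) | Oc1c(OC)cc(Oc2c(OC)cc(OC)cc2OC)c(-c2c(OC)cc(OC)cc2OC)c1OC | intermediate
17 | 2,6-difluoro-4-methoxybenzaldehyde | COc1cc(F)c(C=O)c(F)c1 | starting material
18 | 2-fluoro-4-methoxy-6-[2,6-dimethoxy-4-(2,4,6-trimethoxyphenoxy)-3-(2,4,6-trimethoxyphenyl)phenoxy]benzaldehyde | COc1cc(F)c(C=O)c(Oc2c(OC)cc(Oc3c(OC)cc(OC)cc3OC)c(-c3c(OC)cc(OC)cc3OC)c2OC)c1 | intermediate (not isolated)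
19 | 2,6-bis[2,6-dimethoxy-4-(2,4,6-trimethoxyphenoxy)-3-(2,4,6-trimethoxyphenyl)phenoxy]-4-methoxybenzaldehyde | COc1cc(Oc2c(OC)cc(Oc3c(OC)cc(OC)cc3OC)c(-c3c(OC)cc(OC)cc3OC)c2OC)c(C=O)c(Oc2c(OC)cc(Oc3c(OC)cc(OC)cc3OC)c(-c3c(OC)cc(OC)cc3OC)c2OC)c1 | intermediate
20 | 2,6-bis[2,6-dimethoxy-4-(2,4,6-trimethoxyphenoxy)-3-(2,4,6-trimethoxyphenyl)phenoxy]-4-methoxyphenyl formate | COc1cc(Oc2c(OC)cc(Oc3c(OC)cc(OC)cc3OC)c(-c3c(OC)cc(OC)cc3OC)c2OC)c(OC=O)c(Oc2c(OC)cc(Oc3c(OC)cc(OC)cc3OC)c(-c3c(OC)cc(OC)cc3OC)c2OC)c1 | intermediate (not isolated)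
21 | 2,6-bis[2,6-dimethoxy-4-(2,4,6-trimethoxyphenoxy)-3-(2,4,6-trimethoxyphenyl)phenoxy]-4-methoxyphenol | COc1cc(Oc2c(OC)cc(Oc3c(OC)cc(OC)cc3OC)c(-c3c(OC)cc(OC)cc3OC)c2OC)c(O)c(Oc2c(OC)cc(Oc3c(OC)cc(OC)cc3OC)c(-c3c(OC)cc(OC)cc3OC)c2OC)c1 | intermediate
22 | 2-chloro-1,3-dimethoxybenzene | COc1cccc(OC)c1Cl | starting material
23 | 2-(4-chloro-3,5-dimethoxyphenyl)-4,4,5,5-tetramethyl-1,3,2-dioxaborolane | COc1cc(B2OC(C)(C)C(C)(C)O2)cc(OC)c1Cl | intermediate (not isolated)
24 | 2-chloro-5-iodo-1,3-dimethoxybenzene | COc1cc(I)cc(OC)c1Cl | intermediate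
25 | 2-(4-chloro-3,5-dimethoxyphenoxy)-5-methoxy-1,3-bis[2,6-dimethoxy-4-(2,4,6-trimethoxyphenoxy)-3-(2,4,6-trimethoxyphenyl)phenoxy]benzene | COc1cc(Oc2c(OC)cc(Oc3c(OC)cc(OC)cc3OC)c(-c3c(OC)cc(OC)cc3OC)c2OC)c(Oc2cc(OC)c(Cl)c(OC)c2)c(Oc2c(OC)cc(Oc3c(OC)cc(OC)cc3OC)c(-c3c(OC)cc(OC)cc3OC)c2OC)c1 | intermediate
26 | CNP0275555.0, 4-(4-chloro-3,5-dihydroxyphenoxy)-3,5-bis[2,6-dihydroxy-4-(2,4,6-trihydroxyphenoxy)-3-(2,4,6-trihydroxyphenyl)phenoxy]phenol | Oc1cc(O)c(Oc2cc(O)c(Oc3cc(O)cc(Oc4c(O)cc(Oc5c(O)cc(O)cc5O)c(-c5c(O)cc(O)cc5O)c4O)c3Oc3cc(O)c(Cl)c(O)c3)c(O)c2-c2c(O)cc(O)cc2O)c(O)c1 | target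

**Step count.** Total: 10 steps. Longest linear sequence: 9 steps (steps 1–7, 9, 10); step 8 is a one-step side branch.

**Steps most likely to fail**

Step 4. Both partners are ortho-crowded and the iodide is very electron-rich, so C–O bond formation at copper may be slower than protodeiodination of 14 and oxidative self-coupling of the phenoxide. The fallback sets out from 13 and comes back at 15; ring A is brought in as an aldehyde-activated electrophile and its para oxygen is installed afterwards. Compound 13 is coupled with commercial 4-bromo-3,5-dimethoxybenzaldehyde (CuI, picolinic acid, K3PO4, DMSO, 90 °C), whose para formyl group makes the halide far more reactive in copper-mediated substitution. This should give 4-[3,5-dimethoxy-4-(methoxymethoxy)-2-(2,4,6-trimethoxyphenyl)phenoxy]-3,5-dimethoxybenzaldehyde F1. Dakin oxidation (mCPBA, CH2Cl2, 0 °C) converts it into the aryl formate F2, methanolysis (K2CO3, MeOH) gives the phenol F3, and O-methylation (MeI, K2CO3, acetone) returns 15.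

Step 6. The second fluoride displacement may stall once the first aryloxy group has made the ring more electron-rich and more crowded, while the free formyl group is slowly degraded by hot carbonate. The fallback sets out from 16 and comes back at 19; it replaces the aldehyde by a more strongly activating, base-inert nitrile. Compound 16 (2.2 equiv) and commercial 2,6-difluoro-4-methoxybenzonitrile (Cs2CO3, DMSO, 120 °C) should give, through the monoether fluoronitrile F4, the 2,6-bis(aryloxy)-4-methoxybenzonitrile F5. Partial reduction with i-Bu2AlH (toluene, −78 → 0 °C) leads to the aldimine F6, which dilute HCl hydrolyses on work-up to aldehyde 19.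

Step 9. The phenoxide of 21, flanked by two large aryloxy groups and easily oxidised by copper salts, may fail to couple, so that 24 is only reduced or homocoupled. The fallback sets out from 24 and 21 and comes back at 25; it uses metal-free arylation with a diaryliodonium salt. Iodide 24 is oxidised (mCPBA, TsOH·H2O, MeCN) to the [hydroxy(tosyloxy)iodo]arene F7, which in the same pot arylates 1,3,5-trimethoxybenzene 2 to give (4-chloro-3,5-dimethoxyphenyl)(2,4,6-trimethoxyphenyl)iodonium tosylate F8. The potassium salt of 21 (t-BuOK, THF/toluene, rt) adds to the trivalent iodine centre, and ligand coupling should transfer the less electron-rich aryl group to oxygen, giving 25 and 2-iodo-1,3,5-trimethoxybenzene (14).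

**Further compounds**

F1 | step 4 | 4-[3,5-dimethoxy-4-(methoxymethoxy)-2-(2,4,6-trimethoxyphenyl)phenoxy]-3,5-dimethoxybenzaldehyde | O=Cc1cc(OC)c(Oc2cc(OC)c(OCOC)c(OC)c2-c2c(OC)cc(OC)cc2OC)c(OC)c1
F2 | step 4 | 4-[3,5-dimethoxy-4-(methoxymethoxy)-2-(2,4,6-trimethoxyphenyl)phenoxy]-3,5-dimethoxyphenyl formate | O=COc1cc(OC)c(Oc2cc(OC)c(OCOC)c(OC)c2-c2c(OC)cc(OC)cc2OC)c(OC)c1
F3 | step 4 | 4-[3,5-dimethoxy-4-(methoxymethoxy)-2-(2,4,6-trimethoxyphenyl)phenoxy]-3,5-dimethoxyphenol | Oc1cc(OC)c(Oc2cc(OC)c(OCOC)c(OC)c2-c2c(OC)cc(OC)cc2OC)c(OC)c1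
F4 | step 6 | 2-fluoro-4-methoxy-6-[2,6-dimethoxy-4-(2,4,6-trimethoxyphenoxy)-3-(2,4,6-trimethoxyphenyl)phenoxy]benzonitrile | COc1cc(F)c(C#N)c(Oc2c(OC)cc(Oc3c(OC)cc(OC)cc3OC)c(-c3c(OC)cc(OC)cc3OC)c2OC)c1
F5 | step 6 | 2,6-bis[2,6-dimethoxy-4-(2,4,6-trimethoxyphenoxy)-3-(2,4,6-trimethoxyphenyl)phenoxy]-4-methoxybenzonitrile | COc1cc(Oc2c(OC)cc(Oc3c(OC)cc(OC)cc3OC)c(-c3c(OC)cc(OC)cc3OC)c2OC)c(C#N)c(Oc2c(OC)cc(Oc3c(OC)cc(OC)cc3OC)c(-c3c(OC)cc(OC)cc3OC)c2OC)c1
F6 | step 6 | 2,6-bis[2,6-dimethoxy-4-(2,4,6-trimethoxyphenoxy)-3-(2,4,6-trimethoxyphenyl)phenoxy]-4-methoxybenzaldimine | COc1cc(Oc2c(OC)cc(Oc3c(OC)cc(OC)cc3OC)c(-c3c(OC)cc(OC)cc3OC)c2OC)c(C=N)c(Oc2c(OC)cc(Oc3c(OC)cc(OC)cc3OC)c(-c3c(OC)cc(OC)cc3OC)c2OC)c1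
F7 | step 9 | [hydroxy(tosyloxy)iodo]-4-chloro-3,5-dimethoxybenzene | COc1cc(I(O)OS(=O)(=O)c2ccc(C)cc2)cc(OC)c1Cl
F8 | step 9 | (4-chloro-3,5-dimethoxyphenyl)(2,4,6-trimethoxyphenyl)iodonium 4-methylbenzenesulfonate | COc1cc([I+]c2c(OC)cc(OC)cc2OC)cc(OC)c1Cl.Cc1ccc(S(=O)(=O)[O-])cc1
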